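The numbers in the tables were computed for an exercise.

Coupling partner is conserved in our books: we take each unit charged to stand free, to sit on the catalyst, or to have been spent on a target, one unit per target.

in all of them: substrate 0.40 M

| run | coupling partner | free catalyst | temperature | remark | time |
|---|---|---|---|---|---|
| east | 0.98 equiv | 3.7 mol% | 15 °C | run made earlier |  |
| north-east | 1.6 equiv | 3.7 mol% | 35 °C | run made earlier |  |
| south-east | 2.2 equiv | 3.7 mol% | 15 °C | run made earlier |  |
| north | 0.90 equiv | 5.7 mol% | 35 °C | run made earlier |  |
| Friday's | 2.70 equiv | 12 mol% |  | at 50 °C throughout | 50 h |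
| Saturday's | 0.900 equiv | 3.7 mol% |  | at 20 °C until 15 h, from then on at 50 °C | 50 h |

| run | time / h | target / % |
|---|---|---|
| east | 8.00 | 1.4 |
| east | 15.0 | 3.3 |
| east | 20.0 | 3.8 |
| east | 30.0 | 6.9 |
| east | 40.0 | 9.7 |
| north-east | 1.33 | 1.3 |
| north-east | 2.50 | 3.1 |
| north-east | 5.00 | 7.4 |
| north-east | 10.0 | 15.7 |
| north-east | 20.0 | 30.7 |
| south-east | 3.00 | 0 |
| south-east | 5.00 | 0.7 |
| south-east | 10.0 | 1.9 |
| south-east | 20.0 | 4.4 |
| south-east | 40.0 | 10.3 |
| north | 1.33 | 1.8 |
| north | 2.50 | 5.2 |
| north | 5.00 | 11.2 |
| north | 10.0 | 23.1 |
| north | 20.0 | 43.7 |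

(scatter of a reading: 0.3 percentage points)



- the flask that ends with the higher amount of target, in percent of the substrate charged, or "neither" when 2 percentage points or less lies between them (Friday's / Saturday's / neither)
- final target, as a percentage of the substrate charged, in Friday's
- final target, as a percentage of the substrate charged, in Saturday's

**The ledger.** Saturday's flask holds 0.900 equiv of coupling partner per substrate, so partner is its limiting reagent. The first entry is the catalyst. The south-east run read 0 % at 3.00 h, a lag we take to mean that the catalyst loads up before target appears, so we book one partner on each catalyst, 3.7 mol% in Saturday's. The second entry is target, and it gets the rest, 86.3 %. This is the partner budget: charged partner less the catalyst loading, the target we expect once partner has run down. In Friday's the same subtraction gives 258 %, more than the substrate charged, so there substrate closes the books.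

**The clock.** Can the time spend that budget? The east and south-east runs read 9.7 % and 10.3 % at 40.0 h despite their different partner charges, so we let c(substrate) decay with a first-order constant k that ignores partner. The last readings of the east and north-east runs give 0.00255 h⁻¹ at 15 °C and 0.0183 h⁻¹ at 35 °C. Continuing that growth by the same factor per degree to 50 °C, a rough step, gives 0.0805 h⁻¹. Saturday's has 35.0 h at that temperature, which by this k would convert 94.0 %. That is more than the budget, so we expect partner to stop Saturday's near 86.3 %.

The north run gives 0.0287 h⁻¹, which is 1.57 times north-east's for 1.54 times the catalyst; the two runs also differ in partner, which our k ignores, so we scale k with loading. Friday's k times its time then comes to 13.1, and we expect its substrate to be converted completely, higher than Saturday's.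

**The result.** The forecast said Friday's, with 98 % (88 % to 100 %) for Friday's and 86 % (72 % to 90 %) for Saturday's, because “0.90 equiv partner caps it near 90%”. The simulation gives Friday's: >99.9 % in Friday's and 85.3 % in Saturday's.

    coupling partner + free catalyst → catalyst intermediate A (k = 81.0 M⁻¹ h⁻¹, Ea = 66.0 kJ mol⁻¹)
    catalyst intermediate A ⇌ catalyst intermediate B (K = 0.200, k = 64.0 h⁻¹, Ea = 87.0 kJ mol⁻¹, ΔH = −10.0 kJ mol⁻¹)
    catalyst intermediate B → by-product + catalyst intermediate C (k = 1.50 h⁻¹, Ea = 93.0 kJ mol⁻¹)
    substrate + catalyst intermediate C ⇌ catalyst intermediate D (K = 1.80 M⁻¹, k = 1.00 M⁻¹ h⁻¹, Ea = 51.0 kJ mol⁻¹, ΔH = −53.0 kJ mol⁻¹)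
    catalyst intermediate D → catalyst intermediate E (k = 2.70 h⁻¹, Ea = 82.0 kJ mol⁻¹)
    catalyst intermediate E ⇌ free catalyst + target (K = 0.550 M, k = 1.70 h⁻¹, Ea = 86.0 kJ mol⁻¹, ΔH = −76.0 kJ mol⁻¹)
    (constants at 20 °C)

**Books closed.** Saturday's still holds 1.2 % of its own partner charge at 50.0 h. Taking that from the budget leaves 85.2 %, beside the 85.3 % of target in the flask, where 2.70 % of the catalyst charge stands free although the budget booked all of it as loaded. Now take a neighbour of Saturday's charged with 0.540 equiv of partner. Its budget is 50.3 %. That neighbour ends with 0 % of its partner charge left, 13.0 % of its catalyst charge free, 46 % of its substrate still unbound, 3.22 % of the substrate held as catalyst intermediate E, and 50.8 % of target.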